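## Structural features

Labdane numbering is used throughout: ring A is C1–C5 plus C10 and ring B is C5–C10. C18 is the 4α-methyl, C19 the 4β-ester carbon, C20 the carbon on C10 and C17 the exocyclic CH2 on C8. C11–C12 is the ethylene link and C13–C16 the butenolide, with its carbonyl at C16.

The target is a trans-decalin with the configuration 4S,5R,9S,10S. C9 carries a two-carbon chain that ends at the α-position of a butenolide. The four stereocentres C4, C5, C10 and C9 are contiguous. C4 and C10 are quaternary and stand 1,3 to each other, with C19 and C20 both axial on the β face, and C11 on C9 is cis to C20.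

The fragile groups are:
- the 1,1-disubstituted C8=C17 alkene, which moves into the ring under acid and is the first alkene to be hydrogenated;
- the butenolide, which is sensitive to base, nucleophiles and hydrogen;
- the C20 carbon, which at the alcohol oxidation level lies 1,3-diaxial to the C19 ester and can lactonise onto it under basic conditions.

The real difficulty is the vicinal C9/C10 pair next to the methylene, with quaternary C10 facing quaternary C4. The key step exploits three facts: C20 and C11 are cis on the adjacent atoms C10 and C9, C8 is sp2 with an exocyclic carbon, and ring B can be closed onto a ring A diene C10=C5–C6=C7. A buta-2,3-dienoate hung from the C20 oxygen therefore supplies C11, C9, C8 and C17 in one cycloaddition.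

## Logic of the disconnections

24 ⇒ 23. No skeletal bond is cut; the C20 aldehyde is taken back to the primary alcohol. The aldehyde is non-enolisable, so a mild neutral oxidation as the last step puts no stereocentre at risk. The demand is that the C20 alcohol is freed only under non-basic conditions, because it sits 1,3-diaxial to the C19 ester.

23 ⇒ 22. The C8=C17 alkene and the C20 hydroxyl are tied together as a β-bromo ether (bonds C8–O and C17–Br). One temporary ring protects both the alkene and the alcohol through the hydrogenation, the olefination and the cross-coupling, and a single zinc-induced elimination releases both. A diol mask with a later Corey–Winter olefination was weighed and set aside: it needs more steps and would expose a free C20 alkoxide to base beside the C19 ester.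

22 ⇒ 19 + 20. The C12–C13 bond is cut between an sp3 boron nucleophile at C12 and the α-bromo butenolide. The whole heterocycle arrives in one step with its double bond in place. The forward step must tolerate the lactone and leave the neopentyl C17 bromide alone.

19 ⇒ 18 ⇒ 17. The C11=C12 bond is cut (one-carbon olefination of the C11 aldehyde), and the aldehyde is taken back to the C11 alcohol. C12 is thus added to the carbon that the lactone carbonyl supplied. The demand is that C9, α to the aldehyde, keeps or regains its equatorial substituent.

17 ⇒ 16. The C5–H and C6–H bonds are removed to give back the C5=C6 alkene. The ether bridge over the β face of ring B directs hydrogen to the α face, which gives the trans ring fusion. The alkene is hindered, so the step needs a forcing but bromide-tolerant catalyst.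

16 ⇒ 15. The C8–O and C17–Br bonds are removed, giving back the free 1,4-diol with both alkenes. The forward bromoetherification must choose the C8=C17 bond and the C20 hydroxyl; only this pair can close a five-membered ring at a tertiary carbon.

15 ⇒ 14. No skeletal bond is cut; the diol is re-closed to the C11,C20 γ-lactone. The forward reduction must distinguish the lactone from the neopentyl C19 ester.

14 ⇒ 13 (key disconnection). The C7–C8 and C9–C10 bonds are cut. Ring B and the lactone disappear together, and two stereocentres, the quaternary C10 and the exocyclic alkene are traced to a monocyclic ester. The forward cycloaddition must use the conjugated bond of the allene and must add to the ring A face opposite the C19 ester.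

13 ⇒ 11 + 12. The ester C–O bond at C20 is cut. The tether is made in one step from the dienyl alcohol and the allenic acid; the coupling must not isomerise or oligomerise the allenoate.

11 ⇒ 10 ⇒ 8 + 9. The aldehyde is taken back from the alcohol, and the C5–C6 bond is cut between a vinylboron reagent and a β-bromo enal. Keeping C20 as an aldehyde until after the coupling means C19 and C20 are never two esters that must be told apart.

8 ⇒ 6. The C10–C20 bond is cut and the C5–Br bond is exchanged for the ketone. One haloformylation of the ketone installs both the C20 carbon and the leaving group at C5. It can occur only on the C10 side, because C4 is quaternary.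

6 ⇒ 3 ⇒ 1 + 2. The C4–C18 bond is cut. The quaternary centre comes from methylation of a β-keto ester whose enamine with an amino acid ester controls the face. This one step carries the absolute configuration of the whole route.

## Other disconnections considered

Alternative 1: The cut runs through ring A at C3–C4 and rejoins C1 to the oxygen of the C19 carboxyl, so the ring A acid A1 is traced to the vinyl δ-lactone A2. In the forward direction A2 is converted to its silyl ketene acetal. Because the ketene acetal and the allylic C–O bond lie in the same six-membered ring, it can rearrange only through a boat (Ireland–Claisen). The shift forms C3–C4, frees the C19 acid and leaves a C1=C2 alkene.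
- In favour: the quaternary C4 and its relation to C5 come from a stereospecific sigmatropic step of fixed geometry, and the acid appears at the correct oxidation level.
- Against: after the key step ring B, C9, the configuration of C10 and the methylene are all still missing. The two CH2OPMB arms on C10 of A1 are identical and must later be told apart. A2 already needs three stereocentres in a defined relation.
- Comparison: on the C4/C5 pair this alternative is the better plan. Chirality transfer through a rigid boat is more predictable than the facial choice that step 7 asks of C4, and no hydrogenation is needed to set C5. On the structure as a whole the chosen cycloaddition does more in one step. Both key steps are concerted pericyclic reactions of similar reliability. In step count the alternative is expected to be clearly longer.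

Alternative 2: The cuts are C9–C11 and C1–C10, so the trans-decalin nitrile A3 is traced to the alkenenitrile A4 and the organocopper reagent A5 (monovalent copper). In the forward direction A5 adds to C9 of A4, and the metalated nitrile at C10 displaces the C1 chloride in a 6-exo-tet closure of ring A.
- In favour: two C–C bonds, ring A and the C9 and C10 centres are made in one flask, and the plan is convergent.
- Against: A5 is a β-oxygenated organometallic and is prone to β-elimination. Alkenenitriles are reluctant acceptors, and C9 is flanked by the C8 ketal. The closure must place the nitrile axial, cis to the C19 ester. A4 already contains the vicinal C4/C5 pair, an acyclic quaternary centre beside a ring stereocentre. The C8 ketal must later become the methylene next to an epimerisable C9.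
- Comparison: on C20 this alternative is the better plan. The angular nitrile is one hydride reduction from the aldehyde, whereas the chosen route needs a lactone reduction and a late oxidation. It is also more convergent. Mechanistically it is an ionic tandem sequence in which three stereochemical relations (C9/C5, C10/C5, C9/C10) rest on conformational preferences. The cycloaddition fixes C9/C10 through the tether and leaves one open question. Step economy is judged roughly equal.

Alternative 3: The cuts are C5–C10 across a ten-membered ring and C4–CH3, so the bicyclic aldehyde ester A6 is traced to the cyclodecene A7. In the forward direction the C10 aldehyde of A7 is enolised, the enolate adds across the ring to C5 of the enoate and closes both six-membered rings, and the resulting C4 ester enolate is trapped with iodomethane in the same flask.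
- In favour: both rings and the C5, C10 and C4 centres form in one operation. Every oxidation level is final and the methylene is already present, so only the side chain remains after A6.
- Against: the difficulty is moved into A7, a medium ring with a trisubstituted enoate of defined geometry, a 1,1-disubstituted alkene and an enolisable aldehyde. The stereochemical result depends on which ring conformer reacts. An α-branched aldehyde enolate must form a quaternary centre in a reversible addition, with aldol pathways open.
- Comparison: after the key step this alternative is clearly better in step and redox economy, and it sets both quaternary centres at once. A reversible Michael step could also favour the trans-decalin thermodynamically, which is an advantage over the kinetic facial choice of step 7. Against this, the chosen route reaches its cycloaddition precursor in six steps from simple materials, whereas A7 needs a long and uncertain medium-ring synthesis.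

Key step: step 7

Remark on the chemistry (assumption): the sense of induction in step 2 depends on the auxiliary enantiomer and the lithium-coordinating additive. The D-valine ester with HMPA in toluene is taken to deliver the (S) ketone 6; L-valine tert-butyl ester (or THF in place of HMPA) would be used if the sense is the opposite.

## Steps

Step 1
Reactants: 1 methyl 2-oxocyclohexane-1-carboxylate; 2 D-valine tert-butyl ester (free base)
Product: 3 methyl 2-{[(2R)-1-tert-butoxy-3-methyl-1-oxobutan-2-yl]amino}cyclohex-1-ene-1-carboxylate
Conditions: BF3·OEt2 (cat.), toluene, reflux, Dean–Stark trap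
Reagents that add atoms: none
Why: Condensation of the β-keto ester with the primary amine should give the hydrogen-bonded enamino ester, driven by removal of water; it attaches the chiral auxiliary for the alkylation.

Step 2
Reactants: 3
Product: 6 methyl (1S)-1-methyl-2-oxocyclohexane-1-carboxylate, via lithium aza-enolate 4 (not isolated), via methylated imine 5 (not isolated)
Conditions: LiN(iPr)2, toluene, −78 °C; HMPA; MeI, −78 °C; then 1 M aq HCl, rt
Reagents that add atoms: iodomethane, CI; water, O; lithium diisopropylamide, [Li+].CC(C)[N-]C(C)C (lithium stays only in 4)
Why: Deprotonation should give a chelated lithium aza-enolate in which the valine ester carbonyl is bound to lithium, so the two faces of C4 differ and, with HMPA present, iodomethane enters from the Re face, setting C4 (asymmetric alkylation of an amino acid ester enamine of a β-keto ester). Mild acid hydrolysis of the imine should return the ketone and release the auxiliary for recovery.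

Step 3
Reactants: 6
Product: 8 methyl (1R)-2-bromo-3-formyl-1-methylcyclohex-2-ene-1-carboxylate, via bromovinyl iminium bromide 7 (not isolated)
Conditions: PBr3, DMF, CHCl3, 0 → 60 °C; then aq NaOAc
Reagents that add atoms: N,N-dimethylformamide, CN(C)C=O; phosphorus tribromide, BrP(Br)Br; water, O
Why: Ketone 6 can enolise only towards C10, so the bromomethyleniminium reagent should formylate there and exchange the carbonyl oxygen for bromide; hydrolysis gives the β-bromo enal (Vilsmeier–Haack–Arnold haloformylation). The quaternary C4 is untouched; its descriptor changes only because bromine alters the priorities.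

Step 4
Reactants: 8; 9 potassium vinyltrifluoroborate
Product: 10 methyl (1S)-2-ethenyl-3-formyl-1-methylcyclohex-2-ene-1-carboxylate
Conditions: PdCl2(dppf)·CH2Cl2 (5 mol %), Cs2CO3, THF–H2O (9:1), 75 °C
Reagents that add atoms: none
Why: The β-bromo enal is an activated partner for oxidative addition to zerovalent palladium, and transmetalation from the vinyltrifluoroborate followed by reductive elimination should give the vinyl enal (Suzuki–Miyaura coupling). The aldehyde and the hindered ester are spectators.

Step 5
Reactants: 10
Product: 11 methyl (1S)-2-ethenyl-3-(hydroxymethyl)-1-methylcyclohex-2-ene-1-carboxylate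
Conditions: NaBH4, CeCl3·7H2O, MeOH, −20 °C
Reagents that add atoms: none
Why: Luche reduction should reduce the conjugated aldehyde 1,2-selectively and leave the methyl ester on the quaternary carbon alone, so C19 and C20 never need to be distinguished as two esters.

Step 6
Reactants: 11; 12 buta-2,3-dienoic acid
Product: 13 methyl (1S)-3-[(buta-2,3-dienoyloxy)methyl]-2-ethenyl-1-methylcyclohex-2-ene-1-carboxylate
Conditions: DCC, DMAP (5 mol %), CH2Cl2, −20 → 0 °C
Reagents that add atoms: none
Why: Carbodiimide activation (Steglich esterification) should acylate the primary allylic alcohol below 0 °C, where amine-induced oligomerisation of the allenoate is slow. The ester is used at once in step 7.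

Step 7
Reactants: 13
Product: 14 methyl 12,13,14,15,16-pentanorlabda-5,8(17)-dien-11,20-olid-19-oate (cis-fused γ-lactone; 4α-methyl; C19 ester β; 9α-H)
Conditions: MeCN (0.01 M), BHT (cat.), sealed tube, 100 °C
Reagents that add atoms: none
Why: The s-cis C10=C5–C6=C7 diene should add to the conjugated C9=C8 bond of the allenoate in a concerted, asynchronous [4+2] cycloaddition, forming C9–C10 and C7–C8 and leaving C8=C17 exocyclic. The closest known reaction types are thermal type 1 intramolecular Diels–Alder reactions of ester-tethered trienes and Diels–Alder reactions of allenic esters at their α,β bond. Ring B closes as the six-membered cycloaddition ring; the γ-lactone closes as the three-atom tether ring C20–O–C11, which spans C9–C10 from the inside position of the diene terminus and so can only be cis-fused. C9 is therefore set by the tether, with C11 and C20 on the same face. C10 is set by the diene face and depends on C4 alone: in the ring A half-chair the planar ester is expected to take the pseudoaxial site, and C9 with its inward hydrogen should then add to the opposite, α face. This bias is modest, so the diastereomeric adduct is to be removed by chromatography or crystallisation at this stage. Site selectivity for the α,β bond follows from its low LUMO and the five-membered tether ring, whereas the distal bond is unactivated and would need a six-membered tether ring. The polar solvent stabilises the s-cis ester rotamer needed for closure, which keeps the temperature below that of a [1,5] hydrogen shift from C20 to C7, and neutral conditions keep the β,γ-unsaturated lactone from moving into conjugation.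

Step 8
Reactants: 14
Product: 15 methyl 11,20-dihydroxy-12,13,14,15,16-pentanorlabda-5,8(17)-dien-19-oate
Conditions: LiBH4, THF, 0 °C → rt
Reagents that add atoms: none
Why: LiBH4 should reduce the strained γ-lactone to the 1,4-diol much faster than the neopentyl C19 methyl ester, and it is not basic enough to enolise C9 (chemoselective hydride reduction). Once C11 is an alcohol, C9 is no longer acidic.

Step 9
Reactants: 15
Product: 16 methyl 17-bromo-8β,20-epoxy-11-hydroxy-12,13,14,15,16-pentanorlabd-5-en-19-oate
Conditions: NBS, NaHCO3, CH2Cl2, 0 °C, dark
Reagents that add atoms: N-bromosuccinimide, O=C1CCC(=O)N1Br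
Why: The bromonium ion of the exposed C8=C17 bond should be captured 5-exo at the tertiary C8 by the C20 hydroxyl, which lies 1,3-diaxial to C8 on the β face (bromoetherification). The C11 hydroxyl could close only a four-membered or a 5-endo ring, and C5=C6 is shielded by two quaternary neighbours. The temporary C8 centre (O β, CH2Br α) is fixed by the bridge.

Step 10
Reactants: 16
Product: 17 methyl 17-bromo-8β,20-epoxy-11-hydroxy-12,13,14,15,16-pentanor-5α-labdan-19-oate
Conditions: H2 (20 bar), PtO2, EtOAc, rt
Reagents that add atoms: none
Why: The β face of C5=C6 is roofed by the C8–O–C20 bridge and flanked by the axial C19 ester, so cis addition of hydrogen on the catalyst surface should occur from the α face and give the 5α hydrogen and the trans ring fusion. Platinum in a neutral solvent is chosen because it is slow to cleave a primary alkyl bromide.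

Step 11
Reactants: 17
Product: 18 methyl 17-bromo-8β,20-epoxy-11-oxo-12,13,14,15,16-pentanor-5α-labdan-19-oate
Conditions: Dess–Martin periodinane, NaHCO3, CH2Cl2, 0 °C → rt
Reagents that add atoms: none
Why: Buffered Dess–Martin oxidation should convert the only free hydroxyl into the aldehyde without epimerising C9.

Step 12
Reactants: 18
Product: 19 methyl 17-bromo-8β,20-epoxy-13,14,15,16-tetranor-5α-labd-11-en-19-oate
Conditions: Ph3PCH3Br, KOtBu, THF, 0 °C → rt
Reagents that add atoms: methyltriphenylphosphonium bromide, C[P+](c1ccccc1)(c1ccccc1)c1ccccc1.[Br-]
Why: Wittig methylenation should add C12 to the hindered aldehyde; C20 is locked in the ether, so no alkoxide is formed next to the C19 ester. Any enolisation at C9 returns the equatorial, required configuration, and the C17 bromide has no β hydrogen and a neopentyl carbon, so it cannot eliminate or be displaced.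

Step 13
Reactants: 19; 20 3-bromofuran-2(5H)-one
Product: 22 methyl 17-bromo-8β,20-epoxy-5α-labd-13-en-16,15-olid-19-oate, via B-alkyl-9-BBN borane 21 (not isolated)
Conditions: 9-BBN-H, THF, 0 °C → rt; then 20, PdCl2(dppf) (5 mol %), AsPh3, Cs2CO3, DMF–H2O, rt
Reagents that add atoms: 9-borabicyclo[3.3.1]nonane, [H]B1C2CCCC1CCC2 (boron and its ring stay only in 21)
Why: Hydroboration should place boron on the terminal C12, and the B-alkyl Suzuki–Miyaura coupling with the α-bromo butenolide, an α-halo enoate partner, should form C12–C13 with the ring double bond already in place. The unactivated neopentyl C17 bromide does not add to zerovalent palladium under these conditions.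

Step 14
Reactants: 22
Product: 23 methyl 20-hydroxylabda-8(17),13-dien-16,15-olid-19-oate
Conditions: Zn dust (activated), NH4Cl, EtOH–H2O (9:1), 70 °C
Reagents that add atoms: none
Why: Zinc should insert into the C17–Br bond, and the β-alkoxy organozinc should expel the C8–O bond (Boord-type reductive elimination, as in the Bernet–Vasella fragmentation), regenerating the C8=C17 alkene and the C20 alcohol in one step. NH4Cl protonates the alkoxide at once so that it cannot attack the C19 ester, and the butenolide is not reduced by zinc under these conditions.

Step 15
Reactants: 23
Product: 24 methyl (4S,5R,9S,10S)-20-oxolabda-8(17),13-dien-16,15-olid-19-oate (CNP0175906.1)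
Conditions: Dess–Martin periodinane, NaHCO3, CH2Cl2, rt
Reagents that add atoms: none
Why: Neutral Dess–Martin oxidation of the neopentyl alcohol should give the non-enolisable C20 aldehyde without affecting the exocyclic alkene, the butenolide or the ester.

## Compound list

1 | methyl 2-oxocyclohexane-1-carboxylate | COC(=O)C1CCCCC1=O | starting material
2 | D-valine tert-butyl ester | CC(C)[C@@H](N)C(=O)OC(C)(C)C | starting material
3 | methyl 2-{[(2R)-1-tert-butoxy-3-methyl-1-oxobutan-2-yl]amino}cyclohex-1-ene-1-carboxylate | COC(=O)C1=C(N[C@H](C(C)C)C(=O)OC(C)(C)C)CCCC1 | intermediate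
4 | lithium aza-enolate of 3 (N-lithiated enamino ester; not isolated) | [Li+].COC(=O)C1=C([N-][C@H](C(C)C)C(=O)OC(C)(C)C)CCCC1 | intermediate
5 | tert-butyl N-[(2S)-2-(methoxycarbonyl)-2-methylcyclohexylidene]-D-valinate (not isolated) | COC(=O)[C@@]1(C)CCCCC1=N[C@H](C(C)C)C(=O)OC(C)(C)C | intermediate
6 | methyl (1S)-1-methyl-2-oxocyclohexane-1-carboxylate | COC(=O)[C@@]1(C)CCCCC1=O | intermediate
7 | [(2-bromo-3-methoxycarbonyl-3-methylcyclohex-1-en-1-yl)methylidene]dimethyliminium bromide (not isolated) | COC(=O)[C@@]1(C)CCCC(C=[N+](C)C)=C1Br.[Br-] | intermediate
8 | methyl (1R)-2-bromo-3-formyl-1-methylcyclohex-2-ene-1-carboxylate | COC(=O)[C@@]1(C)CCCC(C=O)=C1Br | intermediate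
9 | potassium vinyltrifluoroborate | [K+].C=C[B-](F)(F)F | starting material
10 | methyl (1S)-2-ethenyl-3-formyl-1-methylcyclohex-2-ene-1-carboxylate | COC(=O)[C@@]1(C)CCCC(C=O)=C1C=C | intermediate
11 | methyl (1S)-2-ethenyl-3-(hydroxymethyl)-1-methylcyclohex-2-ene-1-carboxylate | COC(=O)[C@@]1(C)CCCC(CO)=C1C=C | intermediate
12 | buta-2,3-dienoic acid | C=C=CC(=O)O | starting material
13 | methyl (1S)-3-[(buta-2,3-dienoyloxy)methyl]-2-ethenyl-1-methylcyclohex-2-ene-1-carboxylate | C=C=CC(=O)OCC1=C(C=C)[C@@](C)(C(=O)OC)CCC1 | intermediate
14 | methyl 12,13,14,15,16-pentanorlabda-5,8(17)-dien-11,20-olid-19-oate (cis-fused γ-lactone, C11 and C20 β, 9α-H, 4α-methyl, 4β-ester) | C=C1CC=C2[C@](CO3)(CCC[C@]2(C)C(=O)OC)[C@H]1C3=O | intermediate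
15 | methyl 11,20-dihydroxy-12,13,14,15,16-pentanorlabda-5,8(17)-dien-19-oate | C=C1CC=C2[C@](CO)(CCC[C@]2(C)C(=O)OC)[C@H]1CO | intermediate
16 | methyl 17-bromo-8β,20-epoxy-11-hydroxy-12,13,14,15,16-pentanorlabd-5-en-19-oate (8α-CH2Br) | BrC[C@]1(OC2)CC=C3[C@]2(CCC[C@]3(C)C(=O)OC)[C@H]1CO | intermediate
17 | methyl 17-bromo-8β,20-epoxy-11-hydroxy-12,13,14,15,16-pentanor-5α-labdan-19-oate | BrC[C@]1(OC2)CC[C@@H]3[C@]2(CCC[C@]3(C)C(=O)OC)[C@H]1CO | intermediate
18 | methyl 17-bromo-8β,20-epoxy-11-oxo-12,13,14,15,16-pentanor-5α-labdan-19-oate | BrC[C@]1(OC2)CC[C@@H]3[C@]2(CCC[C@]3(C)C(=O)OC)[C@H]1C=O | intermediate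
19 | methyl 17-bromo-8β,20-epoxy-13,14,15,16-tetranor-5α-labd-11-en-19-oate | BrC[C@]1(OC2)CC[C@@H]3[C@]2(CCC[C@]3(C)C(=O)OC)[C@H]1C=C | intermediate
20 | 3-bromofuran-2(5H)-one | O=C1OCC=C1Br | starting material
21 | 12-(9-borabicyclo[3.3.1]nonan-9-yl) derivative of 19 with C11–C12 saturated (not isolated) | BrC[C@]1(OC2)CC[C@@H]3[C@]2(CCC[C@]3(C)C(=O)OC)[C@H]1CCB1C2CCCC1CCC2 | intermediate
22 | methyl 17-bromo-8β,20-epoxy-5α-labd-13-en-16,15-olid-19-oate | BrC[C@]1(OC2)CC[C@@H]3[C@]2(CCC[C@]3(C)C(=O)OC)[C@H]1CCC1=CCOC1=O | intermediate
23 | methyl 20-hydroxylabda-8(17),13-dien-16,15-olid-19-oate | C=C1CC[C@@H]2[C@](CO)(CCC[C@]2(C)C(=O)OC)[C@H]1CCC1=CCOC1=O | intermediate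
24 | methyl (4S,5R,9S,10S)-20-oxolabda-8(17),13-dien-16,15-olid-19-oate | C=C1CC[C@@H]2[C@](C=O)(CCC[C@]2(C)C(=O)OC)[C@H]1CCC1=CCOC1=O | target

## Step count and least certain steps

Total step count: 15. Longest linear sequence: 15 steps (1 → 24); compounds 2, 9, 12 and 20 are purchased side inputs.

Step 7 (key step). The most likely failure is poor facial selectivity. Methyl and CO2Me at C4 differ little in effective size, so addition to the β face of ring A, syn to the ester, may compete and give the lactone that is epimeric at both C9 and C10. A slow cyclisation would also leave time for a [1,5] hydrogen shift from C20 to C7.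
Fallback, from 11 and back at 14: the C19 group is enlarged before the cycloaddition. Reduction of 11 with LiAlH4 should give the diol [(1S)-2-ethenyl-1-methylcyclohex-2-ene-1,3-diyl]dimethanol F1. Its less hindered allylic C20 hydroxyl is esterified selectively with 12 (DCC, −20 °C) to the mono-allenoate F2, and the neopentyl C19 hydroxyl is capped with iPr3SiOTf and 2,6-lutidine to give the triisopropylsilyl ether F3. The CH2OSi(iPr)3 group is far larger than methyl, so it should occupy the pseudoaxial site and block the β face. The same thermal cycloaddition is then expected to give the silyloxymethyl adduct F4 with a clearer preference. HF·pyridine frees the C19 alcohol F5, TEMPO with PhI(OAc)2 in wet MeCN oxidises it to the C19 acid F6, and Me3SiCHN2 gives 14.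

Step 9. The most likely failure is loss of chemoselectivity in the halocyclisation: bromonium formation at the more electron-rich C5=C6 bond, or capture by the C11 hydroxyl after a ring flip.
Fallback, from 15 and back at 16: the C11 hydroxyl is removed from play by a protecting-group detour. Selective silylation of the less hindered primary alcohol (tBuMe2SiCl, imidazole, −20 °C) should give the 11-silyl ether F7. The C20 hydroxyl is then the only internal nucleophile, and it can reach only C8, so NBS should give the silylated bromo ether F8. HF·pyridine returns 16.

Step 10. The most likely failure is no turnover at the hindered trisubstituted alkene, or slow hydrogenolysis of the C17–Br bond under forcing conditions.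
Fallback, from 16 and back at 17, with no new compound (entry F0): surface hydrogenation is replaced by stepwise radical hydrogen-atom transfer with Mn(dpm)3, PhSiH3 and tBuOOH in iPrOH. A hydrogen atom is delivered to C6, and the tertiary C5 radical takes its hydrogen axially, away from the bridge. The C5 configuration then no longer depends on adsorption of the alkene on a metal surface.

Step 13. The most likely failure is degradation of the base-sensitive bromobutenolide, or protodeboronation of the hindered alkylborane before transmetalation.
Fallback, from 19 and back at 22, by enolate alkylation in place of cross-coupling: hydroboration of 19 followed by NaBO3 oxidation should give the C12 alcohol F9, and I2, PPh3 and imidazole convert it to the C12 iodide F10. The lithium enolate of 3-(phenylsulfanyl)oxolan-2-one (LiN(iPr)2, THF–HMPA) is alkylated with F10 to give the α-phenylsulfanyl lactone F11. mCPBA at −78 °C gives the sulfoxide F12, and thermal syn elimination in warm toluene should place the double bond in the ring to give 22.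

## Further compounds

F1 | step 7 | [(1S)-2-ethenyl-1-methylcyclohex-2-ene-1,3-diyl]dimethanol | OC[C@@]1(C)CCCC(CO)=C1C=C
F2 | step 7 | [(3S)-2-ethenyl-3-(hydroxymethyl)-3-methylcyclohex-1-en-1-yl]methyl buta-2,3-dienoate | OC[C@@]1(C)CCCC(COC(=O)C=C=C)=C1C=C
F3 | step 7 | triisopropylsilyl ether of F2 at the C19 oxygen | CC(C)[Si](OC[C@@]1(C)CCCC(COC(=O)C=C=C)=C1C=C)(C(C)C)C(C)C
F4 | step 7 | 19-(triisopropylsilyloxy)-12,13,14,15,16-pentanorlabda-5,8(17)-dien-11,20-olide | C=C1CC=C2[C@](CO3)(CCC[C@]2(C)CO[Si](C(C)C)(C(C)C)C(C)C)[C@H]1C3=O
F5 | step 7 | 19-hydroxy-12,13,14,15,16-pentanorlabda-5,8(17)-dien-11,20-olide | C=C1CC=C2[C@](CO3)(CCC[C@]2(C)CO)[C@H]1C3=O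
F6 | step 7 | 12,13,14,15,16-pentanorlabda-5,8(17)-dien-11,20-olid-19-oic acid | C=C1CC=C2[C@](CO3)(CCC[C@]2(C)C(=O)O)[C@H]1C3=O
F7 | step 9 | methyl 11-(tert-butyldimethylsilyloxy)-20-hydroxy-12,13,14,15,16-pentanorlabda-5,8(17)-dien-19-oate | C=C1CC=C2[C@](CO)(CCC[C@]2(C)C(=O)OC)[C@H]1CO[Si](C)(C)C(C)(C)C
F8 | step 9 | methyl 17-bromo-11-(tert-butyldimethylsilyloxy)-8β,20-epoxy-12,13,14,15,16-pentanorlabd-5-en-19-oate | BrC[C@]1(OC2)CC=C3[C@]2(CCC[C@]3(C)C(=O)OC)[C@H]1CO[Si](C)(C)C(C)(C)C
F0 | step 10 | none | none
F9 | step 13 | methyl 17-bromo-8β,20-epoxy-12-hydroxy-13,14,15,16-tetranor-5α-labdan-19-oate | BrC[C@]1(OC2)CC[C@@H]3[C@]2(CCC[C@]3(C)C(=O)OC)[C@H]1CCO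
F10 | step 13 | methyl 17-bromo-8β,20-epoxy-12-iodo-13,14,15,16-tetranor-5α-labdan-19-oate | BrC[C@]1(OC2)CC[C@@H]3[C@]2(CCC[C@]3(C)C(=O)OC)[C@H]1CCI
F11 | step 13 | methyl 17-bromo-8β,20-epoxy-13-(phenylsulfanyl)-5α-labdan-16,15-olid-19-oate (either C13 epimer) | BrC[C@]1(OC2)CC[C@@H]3[C@]2(CCC[C@]3(C)C(=O)OC)[C@H]1CCC1(Sc2ccccc2)CCOC1=O
F12 | step 13 | methyl 17-bromo-8β,20-epoxy-13-(phenylsulfinyl)-5α-labdan-16,15-olid-19-oate (either C13 epimer) | BrC[C@]1(OC2)CC[C@@H]3[C@]2(CCC[C@]3(C)C(=O)OC)[C@H]1CCC1(S(=O)c2ccccc2)CCOC1=O
A1 | alternative 1 | 5,5-bis{[(4-methoxyphenyl)methoxy]methyl}-1-methyl-6-[4-(trimethylsilyl)but-3-yn-1-yl]cyclohex-3-ene-1-carboxylic acid (C4 and C5 as in the target) | OC(=O)[C@@]1(C)CC=CC(COCc2ccc(OC)cc2)(COCc2ccc(OC)cc2)[C@H]1CCC#C[Si](C)(C)C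
A2 | alternative 1 | 6-ethenyl-5,5-bis{[(4-methoxyphenyl)methoxy]methyl}-3-methyl-4-[4-(trimethylsilyl)but-3-yn-1-yl]oxan-2-one (vinyl trans to the alkynyl chain; either epimer at the methyl-bearing carbon) | C=C[C@H]1OC(=O)C(C)[C@H](CCC#C[Si](C)(C)C)C1(COCc1ccc(OC)cc1)COCc1ccc(OC)cc1
A3 | alternative 2 | methyl 10-cyano-8,8-ethylenedioxy-9-(1,3-dioxolan-2-ylmethyl) trans-decalin-4-carboxylate (labdane numbering; angular nitrile, masked C12 aldehyde) | O1CCOC12CC[C@@H]3[C@](C#N)(CCC[C@]3(C)C(=O)OC)[C@H]2CC1OCCO1
A4 | alternative 2 | methyl 5-chloro-2-(2-cyano-4,4-ethylenedioxycyclohex-2-en-1-yl)-2-methylpentanoate (C4 and C5 as in the target) | N#CC1=CC2(OCCO2)CC[C@H]1[C@](C)(CCCCl)C(=O)OC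
A5 | alternative 2 | (1,3-dioxolan-2-ylmethyl)copper | [Cu]CC1OCCO1
A6 | alternative 3 | methyl 12-[(4-methoxyphenyl)methoxy]-20-oxo-13,14,15,16-tetranorlabd-8(17)-en-19-oate | C=C1CC[C@@H]2[C@](C=O)(CCC[C@]2(C)C(=O)OC)[C@H]1CCOCc3ccc(OC)cc3
A7 | alternative 3 | methyl 7-formyl-6-{2-[(4-methoxyphenyl)methoxy]ethyl}-5-methylidenecyclodec-1-ene-1-carboxylate (ring carbons trans across the enoate double bond; either epimer at the formyl-bearing carbon) | COC(=O)/C1=C\CCC(=C)[C@H](CCOCc2ccc(OC)cc2)C(C=O)CCC1
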